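Everything rests on cutting the C9–C10 bond of the tetrahydrofuran C9–C10–O–C11–C8 (carbocycle numbered C1–C9, C1 carrying the exocyclic CH2, C5 the methyl carbinol). C10 is an OCH2 carbon at the formaldehyde level and C9 carries the C1(=CH2) corner of the nine-membered ring, the imprint of an allylsilane Me3SiCH2–C1=C9 that has trapped a C11–O=CH2 cation. One Lewis-acid step thus closes the tetrahydrofuran, sets C9 trans to C8 and releases the exocyclic methylene. Its precursor is an acyclic C11 methoxymethyl ether with the C8 centre, the E-allylsilane bearing a silyl-capped propargyl group, two differentiated C11 arms and C5 as a naphthylmethyl ether, because an amide there would not outlast the Grignard and hydride steps.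

Key step: step 16

Remark (labels): of the two CH2O groups on C11, arm A is the one that ends as the palmitate and arm B the one that ends as the dienyl group.
Remark (assumption): the facial sense of the titanium tartrate epoxidation (step 7) follows the usual rule, under which L-(+)-tartrate turns allyl alcohol into (S)-glycidol; for 10 this means the (2R,3S)-epoxide.
Remark (assumption): C5 is set by addition to the ring ketone under substrate control (step 23); the sense given there is a conformational prediction, not a secured outcome.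

Step 1
Reactants: 1 butane-1,4-diol; 2 2-(bromomethyl)naphthalene
Product: 3 4-(naphthalen-2-ylmethoxy)butan-1-ol
Conditions: NaH (1 equiv), 1 in excess, THF/DMF, 0 °C to rt
Reagents that add atoms: none
Why: Williamson etherification of the mono-alkoxide of a diol used in excess should give the mono-ether; no stereocentre is involved.

Step 2
Reactants: 3 4-(naphthalen-2-ylmethoxy)butan-1-ol
Product: 4 4-(naphthalen-2-ylmethoxy)butanal
Conditions: TEMPO (cat.), PhI(OAc)2, CH2Cl2, rt
Reagents that add atoms: none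
Why: TEMPO-catalysed (oxoammonium) oxidation of a primary alcohol stops cleanly at the aldehyde.

Step 3
Reactants: 4 4-(naphthalen-2-ylmethoxy)butanal; 5 methyl acrylate
Product: 6 methyl 3-hydroxy-2-methylidene-6-(naphthalen-2-ylmethoxy)hexanoate (racemic)
Conditions: DABCO, MeOH (cat.), rt, several days
Reagents that add atoms: none
Why: Morita–Baylis–Hillman reaction of an unhindered aliphatic aldehyde with an acrylate should give the racemic allylic alcohol, whose carbinol centre is erased in step 4.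

Step 4
Reactants: 6 methyl 3-hydroxy-2-methylidene-6-(naphthalen-2-ylmethoxy)hexanoate
Product: 7 methyl (2Z)-2-(bromomethyl)-6-(naphthalen-2-ylmethoxy)hex-2-enoate
Conditions: NBS, Me2S, CH2Cl2, 0 °C to rt
Reagents that add atoms: N-bromosuccinimide O=C1CCC(=O)N1Br
Why: Corey–Kim-type activation of the alcohol and SN2' attack of bromide move the double bond into conjugation and should give the 2Z bromide (chain trans to the ester), the usual outcome for these adducts.

Step 5
Reactants: 7 methyl (2Z)-2-(bromomethyl)-6-(naphthalen-2-ylmethoxy)hex-2-enoate; 8 4-methoxyphenol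
Product: 9 methyl (2E)-2-[(4-methoxyphenoxy)methyl]-6-(naphthalen-2-ylmethoxy)hex-2-enoate
Conditions: K2CO3, acetone, rt
Reagents that add atoms: none
Why: Williamson substitution of the primary allylic bromide by the phenoxide keeps the alkene geometry, so the aryl ether (arm B) ends cis to the chain, which is also the thermodynamic isomer.

Step 6
Reactants: 9 methyl (2E)-2-[(4-methoxyphenoxy)methyl]-6-(naphthalen-2-ylmethoxy)hex-2-enoate
Product: 10 (2Z)-2-[(4-methoxyphenoxy)methyl]-6-(naphthalen-2-ylmethoxy)hex-2-en-1-ol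
Conditions: i-Bu2AlH (2.5 equiv), CH2Cl2, −78 °C
Reagents that add atoms: none
Why: 1,2-reduction of the conjugated ester by i-Bu2AlH should give the allylic alcohol (arm A hydroxyl) without touching the ethers.

Step 7
Reactants: 10 (2Z)-2-[(4-methoxyphenoxy)methyl]-6-(naphthalen-2-ylmethoxy)hex-2-en-1-ol
Product: 11 [(2R,3S)-2-[(4-methoxyphenoxy)methyl]-3-[3-(naphthalen-2-ylmethoxy)propyl]oxiran-2-yl]methanol
Conditions: Ti(OiPr)4 (cat.), L-(+)-diisopropyl tartrate, t-BuOOH, 4 Å MS, CH2Cl2, −20 °C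
Reagents that add atoms: tert-butyl hydroperoxide CC(C)(C)OO
Why: Sharpless asymmetric epoxidation directed by the arm A hydroxyl; with L-(+)-tartrate the oxygen is delivered to the face that gives the (2R,3S)-epoxide, so reagent control sets C11 and prepares C8 for inversion.

Step 8
Reactants: 11 [(2R,3S)-2-[(4-methoxyphenoxy)methyl]-3-[3-(naphthalen-2-ylmethoxy)propyl]oxiran-2-yl]methanol; 12 tert-butyldimethyl(prop-2-yn-1-yloxy)silane
Product: 15 (2R,3S)-6-[(tert-butyldimethylsilyl)oxy]-2-[(4-methoxyphenoxy)methyl]-3-[3-(naphthalen-2-ylmethoxy)propyl]hex-4-yne-1,2-diol, via lithium acetylide 13 (not isolated), via alkynylalane 14 (not isolated)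
Conditions: 12 (3.5 equiv), n-BuLi, toluene, −78 to 0 °C; Et2AlCl, 0 °C; then 11, toluene, 0 °C to rt
Reagents that add atoms: butyllithium [Li]CCCC (lithium of 13 only); diethylaluminium chloride CC[Al](Cl)CC (aluminium and ethyl groups of 14 only)
Why: Alkynylalane opening of a 2,3-epoxy alcohol: the aluminium alkoxide delivers the alkynyl group to the less substituted oxirane carbon C8 in an SN2 step with inversion, which sets 8S next to the intact C11 carbinol.

Step 9
Reactants: 15 (2R,3S)-6-[(tert-butyldimethylsilyl)oxy]-2-[(4-methoxyphenoxy)methyl]-3-[3-(naphthalen-2-ylmethoxy)propyl]hex-4-yne-1,2-diol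
Product: 16 (2S,3S)-6-[(tert-butyldimethylsilyl)oxy]-1-[(tert-butyldiphenylsilyl)oxy]-2-[(4-methoxyphenoxy)methyl]-3-[3-(naphthalen-2-ylmethoxy)propyl]hex-4-yn-2-ol
Conditions: TBDPSCl, imidazole, CH2Cl2, 0 °C
Reagents that add atoms: tert-butyl(chloro)diphenylsilane CC(C)(C)[Si](Cl)(c1ccccc1)c1ccccc1
Why: Silylation with the bulky chlorosilane is selective for the primary (arm A) hydroxyl over the hindered tertiary one.

Step 10
Reactants: 16 (2S,3S)-6-[(tert-butyldimethylsilyl)oxy]-1-[(tert-butyldiphenylsilyl)oxy]-2-[(4-methoxyphenoxy)methyl]-3-[3-(naphthalen-2-ylmethoxy)propyl]hex-4-yn-2-ol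
Product: 17 (2S,3S)-6-[(tert-butyldimethylsilyl)oxy]-1-[(tert-butyldiphenylsilyl)oxy]-2-(methoxymethoxy)-2-[(4-methoxyphenoxy)methyl]-3-[3-(naphthalen-2-ylmethoxy)propyl]hex-4-yne
Conditions: MOMCl, i-Pr2NEt, Bu4NI (cat.), 1,2-dichloroethane, 60 °C
Reagents that add atoms: chloromethyl methyl ether COCCl
Why: Alkylation of the tertiary alcohol by iodomethyl methyl ether formed in situ (Finkelstein exchange) under amine base should install the acetal that later supplies C10, while strongly basic alkoxide conditions that could move silicon are avoided.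

Step 11
Reactants: 17 (2S,3S)-6-[(tert-butyldimethylsilyl)oxy]-1-[(tert-butyldiphenylsilyl)oxy]-2-(methoxymethoxy)-2-[(4-methoxyphenoxy)methyl]-3-[3-(naphthalen-2-ylmethoxy)propyl]hex-4-yne
Product: 18 (4S,5S)-6-[(tert-butyldiphenylsilyl)oxy]-5-(methoxymethoxy)-5-[(4-methoxyphenoxy)methyl]-4-[3-(naphthalen-2-ylmethoxy)propyl]hex-2-yn-1-ol
Conditions: HF·pyridine, pyridine, THF, 0 °C to rt
Reagents that add atoms: none
Why: Fluoride-mediated desilylation removes the unhindered propargylic TBS ether much faster than the neopentyl-type TBDPS ether, and the acetal is stable to buffered HF.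

Step 12
Reactants: 18 (4S,5S)-6-[(tert-butyldiphenylsilyl)oxy]-5-(methoxymethoxy)-5-[(4-methoxyphenoxy)methyl]-4-[3-(naphthalen-2-ylmethoxy)propyl]hex-2-yn-1-ol
Product: 20 (2E,4S,5S)-6-[(tert-butyldiphenylsilyl)oxy]-2-iodo-5-(methoxymethoxy)-5-[(4-methoxyphenoxy)methyl]-4-[3-(naphthalen-2-ylmethoxy)propyl]hex-2-en-1-ol, via vinylstannane 19 (not isolated)
Conditions: Bu3SnH, PdCl2(PPh3)2 (cat.), THF, 0 °C to rt; then I2, CH2Cl2, 0 °C
Reagents that add atoms: tributylstannane CCCC[SnH](CCCC)CCCC (tin of 19 only); iodine II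
Why: Palladium-catalysed hydrostannation adds H and Sn syn across the alkyne with tin on the carbon next to CH2OH and away from the branched C8 side, and iododestannylation with retention should give the 2E iodide (iodine trans to C8).

Step 13
Reactants: 20 (2E,4S,5S)-6-[(tert-butyldiphenylsilyl)oxy]-2-iodo-5-(methoxymethoxy)-5-[(4-methoxyphenoxy)methyl]-4-[3-(naphthalen-2-ylmethoxy)propyl]hex-2-en-1-ol
Product: 21 (2E,4S,5S)-1-bromo-6-[(tert-butyldiphenylsilyl)oxy]-2-iodo-5-(methoxymethoxy)-5-[(4-methoxyphenoxy)methyl]-4-[3-(naphthalen-2-ylmethoxy)propyl]hex-2-ene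
Conditions: CBr4, PPh3, 2,6-lutidine, CH2Cl2, 0 °C
Reagents that add atoms: tetrabromomethane BrC(Br)(Br)Br
Why: The Appel reaction converts the primary allylic alcohol into the bromide under near-neutral conditions that the acetal, the ethers and the alkenyl iodide tolerate.

Step 14
Reactants: 21 (2E,4S,5S)-1-bromo-6-[(tert-butyldiphenylsilyl)oxy]-2-iodo-5-(methoxymethoxy)-5-[(4-methoxyphenoxy)methyl]-4-[3-(naphthalen-2-ylmethoxy)propyl]hex-2-ene; 22 ethynyltrimethylsilane
Product: 23 (4E,6S,7S)-8-[(tert-butyldiphenylsilyl)oxy]-4-iodo-7-(methoxymethoxy)-7-[(4-methoxyphenoxy)methyl]-6-[3-(naphthalen-2-ylmethoxy)propyl]-1-(trimethylsilyl)oct-4-en-1-yne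
Conditions: CuI (cat.), Bu4NI (cat.), K2CO3, DMF, rt
Reagents that add atoms: none
Why: Copper-catalysed coupling of a terminal alkyne with a primary allylic bromide should form the skipped enyne by direct substitution, since the SN2' site C9 is hindered and the alkenyl iodide does not react with copper acetylides at room temperature.

Step 15
Reactants: 23 (4E,6S,7S)-8-[(tert-butyldiphenylsilyl)oxy]-4-iodo-7-(methoxymethoxy)-7-[(4-methoxyphenoxy)methyl]-6-[3-(naphthalen-2-ylmethoxy)propyl]-1-(trimethylsilyl)oct-4-en-1-yne; 24 (trimethylsilyl)methylmagnesium chloride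
Product: 25 (4E,6S,7S)-8-[(tert-butyldiphenylsilyl)oxy]-7-(methoxymethoxy)-7-[(4-methoxyphenoxy)methyl]-6-[3-(naphthalen-2-ylmethoxy)propyl]-1-(trimethylsilyl)-4-[(trimethylsilyl)methyl]oct-4-en-1-yne
Conditions: Pd(PPh3)4 (cat.), THF, rt
Reagents that add atoms: none
Why: Kumada–Corriu coupling of the alkenyl iodide with the silylmethyl Grignard reagent proceeds with retention and installs the allylsilane last, so that it meets no acid or electrophile before the key step, and the C5 ether tolerates the Grignard reagent.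

Step 16
Reactants: 25 (4E,6S,7S)-8-[(tert-butyldiphenylsilyl)oxy]-7-(methoxymethoxy)-7-[(4-methoxyphenoxy)methyl]-6-[3-(naphthalen-2-ylmethoxy)propyl]-1-(trimethylsilyl)-4-[(trimethylsilyl)methyl]oct-4-en-1-yne
Product: 26 tert-butyl{[(2S,3S,4R)-2-[(4-methoxyphenoxy)methyl]-3-[3-(naphthalen-2-ylmethoxy)propyl]-4-[5-(trimethylsilyl)pent-1-en-4-yn-2-yl]oxolan-2-yl]methoxy}diphenylsilane
Conditions: TMSOTf, 2,6-di-tert-butyl-4-methylpyridine, CH2Cl2, −78 to −30 °C
Reagents that add atoms: none
Why: TMSOTf silylates the methoxy oxygen of the acetal and expels MeOSiMe3, leaving the C11–O=CH2 cation, which is captured by C9, the allylsilane carbon gamma to silicon; loss of Me3Si from the beta-silyl cation at C1 then fixes the alkene as the exocyclic C1=CH2. This is a Prins-type intramolecular Hosomi–Sakurai allylation of a formaldehyde oxocarbenium ion, the established way from a homoallylic acetal carrying an allylsilane to a 3-alkenyltetrahydrofuran. The five-membered ring closes exo with respect to the C9=C1 alkene and endo with respect to the O=C10 bond (O and C10 both in the ring), a mode that oxocarbenium ions accept readily. The new C9 centre is controlled by C8: allylic 1,3-strain with the CH2 group on C1 that is cis to C8 keeps H8 in the alkene plane, so C10, tethered through C11–O, adds to the face that puts the C1 unit trans to the C7 chain (8S gives 9R). The step needs C9 attack to outrun loss of the whole acetal, protodesilylation and capture of the cation by a neighbouring oxygen; the hindered tertiary oxygen steers the silyl Lewis acid to the methoxy oxygen, the pyridine base removes adventitious acid, the silylmethyl group trans to C8 can lie anti to the incoming carbon, and the arm oxygens are an aryl ether and a bulky silyl ether, both poor nucleophiles.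

Step 17
Reactants: 26 tert-butyl{[(2S,3S,4R)-2-[(4-methoxyphenoxy)methyl]-3-[3-(naphthalen-2-ylmethoxy)propyl]-4-[5-(trimethylsilyl)pent-1-en-4-yn-2-yl]oxolan-2-yl]methoxy}diphenylsilane
Product: 27 tert-butyl{[(2S,3S,4R)-4-(5-iodopent-1-en-4-yn-2-yl)-2-[(4-methoxyphenoxy)methyl]-3-[3-(naphthalen-2-ylmethoxy)propyl]oxolan-2-yl]methoxy}diphenylsilane
Conditions: NIS, AgNO3 (cat.), DMF, rt, dark
Reagents that add atoms: N-iodosuccinimide O=C1CCC(=O)N1I
Why: Silver-catalysed desilylative iodination exchanges the alkynyl silicon for iodine under neutral conditions without touching the alkene or the ethers.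

Step 18
Reactants: 27 tert-butyl{[(2S,3S,4R)-4-(5-iodopent-1-en-4-yn-2-yl)-2-[(4-methoxyphenoxy)methyl]-3-[3-(naphthalen-2-ylmethoxy)propyl]oxolan-2-yl]methoxy}diphenylsilane
Product: 28 tert-butyl{[(2S,3S,4R)-4-[(4Z)-5-iodopenta-1,4-dien-2-yl]-2-[(4-methoxyphenoxy)methyl]-3-[3-(naphthalen-2-ylmethoxy)propyl]oxolan-2-yl]methoxy}diphenylsilane
Conditions: 2-nitrobenzenesulfonohydrazide, Et3N, THF/i-PrOH, rt
Reagents that add atoms: none
Why: Diimide reduction: syn transfer of two hydrogens to the iodoalkyne should give the Z-alkenyl iodide while the hindered 1,1-disubstituted alkene reacts far more slowly, and the step is placed before the aldehyde is freed because hydrazides condense with aldehydes.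

Step 19
Reactants: 28 tert-butyl{[(2S,3S,4R)-4-[(4Z)-5-iodopenta-1,4-dien-2-yl]-2-[(4-methoxyphenoxy)methyl]-3-[3-(naphthalen-2-ylmethoxy)propyl]oxolan-2-yl]methoxy}diphenylsilane
Product: 29 3-[(2S,3S,4R)-2-{[(tert-butyldiphenylsilyl)oxy]methyl}-4-[(4Z)-5-iodopenta-1,4-dien-2-yl]-2-[(4-methoxyphenoxy)methyl]oxolan-3-yl]propan-1-ol
Conditions: DDQ, CH2Cl2/pH 7 buffer, 0 °C to rt
Reagents that add atoms: none
Why: Oxidative cleavage of the naphthylmethyl ether by DDQ (hydride abstraction, then hydrolysis) frees the C5 alcohol, the aryl ether and the silyl ether being inert to DDQ.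

Step 20
Reactants: 29 3-[(2S,3S,4R)-2-{[(tert-butyldiphenylsilyl)oxy]methyl}-4-[(4Z)-5-iodopenta-1,4-dien-2-yl]-2-[(4-methoxyphenoxy)methyl]oxolan-3-yl]propan-1-ol
Product: 30 3-[(2S,3S,4R)-2-{[(tert-butyldiphenylsilyl)oxy]methyl}-4-[(4Z)-5-iodopenta-1,4-dien-2-yl]-2-[(4-methoxyphenoxy)methyl]oxolan-3-yl]propanal
Conditions: Dess–Martin periodinane, pyridine, CH2Cl2, rt
Reagents that add atoms: none
Why: Dess–Martin oxidation gives the C5 aldehyde under mild buffered conditions.

Step 21
Reactants: 30 3-[(2S,3S,4R)-2-{[(tert-butyldiphenylsilyl)oxy]methyl}-4-[(4Z)-5-iodopenta-1,4-dien-2-yl]-2-[(4-methoxyphenoxy)methyl]oxolan-3-yl]propanal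
Product: 31 bicyclic allylic alcohol: (3Z)-cyclononene trans-fused to the tetrahydrofuran (8S,9R; C11 as in 26), C1 methylidene, C5 secondary carbinol as both epimers, arm B 4-methoxyphenyl ether, arm A TBDPS ether
Conditions: CrCl2 (8 equiv), NiCl2 (cat.), DMSO/THF, rt, slow addition, about 0.003 M
Reagents that add atoms: none
Why: Nozaki–Hiyama–Kishi reaction: nickel-catalysed insertion into the C4–I bond and transmetalation to chromium give an alkenylchromium species that adds only to the aldehyde, which at high dilution should close the nine-membered ring with retention of the Z-alkene, and both C5 epimers are acceptable because the carbinol is oxidised next.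

Step 22
Reactants: 31 bicyclic allylic alcohol (both C5 epimers)
Product: 32 bicyclic (3Z)-enone: C5 ketone, otherwise as 31
Conditions: Dess–Martin periodinane, pyridine, CH2Cl2, 0 °C
Reagents that add atoms: none
Why: Dess–Martin oxidation of the secondary allylic alcohol converges both epimers on the Z-enone without acid or base that could move the skipped exocyclic alkene into conjugation.

Step 23
Reactants: 32 bicyclic (3Z)-enone
Product: 33 bicyclic tertiary alcohol: (3Z,5S,8S,9R), C5 methyl carbinol, arm B 4-methoxyphenyl ether, arm A TBDPS ether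
Conditions: MeLi, CeCl3 (anhydrous), THF, −78 °C
Reagents that add atoms: methyllithium [Li]C
Why: Organocerium 1,2-addition (weakly basic, carbonyl-selective) should add methyl without enolisation or conjugate addition; the carbonyl oxygen is expected to point to the H8 side, away from the C8–C11 bond with its two bulky arms, so that methyl arrives from the ring periphery and the hydroxyl ends syn to H8, which is 5S.

Step 24
Reactants: 33 bicyclic tertiary alcohol
Product: 34 bicyclic diol: arm B primary alcohol, C5 tertiary alcohol, arm A TBDPS ether (3Z,5S,8S,9R)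
Conditions: (NH4)2Ce(NO3)6, MeCN/H2O, 0 °C
Reagents that add atoms: none
Why: Oxidative dearylation turns the 4-methoxyphenyl ether into benzoquinone and frees the arm B alcohol, while the silyl ether, the alkenes and the tertiary alcohol should survive a short reaction at 0 °C.

Step 25
Reactants: 34 bicyclic diol
Product: 35 bicyclic aldehyde: arm B as CHO on C11, otherwise as 34
Conditions: Dess–Martin periodinane, pyridine, CH2Cl2, 0 °C
Reagents that add atoms: none
Why: Dess–Martin oxidation of the primary alcohol gives an aldehyde that has no alpha hydrogen and so cannot epimerise C11, and the tertiary alcohol cannot be oxidised.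

Step 26
Reactants: 35 bicyclic aldehyde
Product: 36 bicyclic (E)-iodoalkene: C11–CH=CH–I, otherwise as 34
Conditions: CrCl2 (6 equiv), CHI3, THF/dioxane, 0 °C to rt
Reagents that add atoms: iodoform IC(I)I
Why: Takai olefination with the geminal dichromium reagent from CHI3 should give the E-iodoalkene selectively with this hindered aldehyde and tolerates the free tertiary alcohol.

Step 27
Reactants: 36 bicyclic (E)-iodoalkene; 37 4,4,5,5-tetramethyl-2-(2-methylprop-1-en-1-yl)-1,3,2-dioxaborolane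
Product: 38 bicyclic diene: C11–(1E)-4-methylpenta-1,3-dienyl, arm A TBDPS ether, C5 tertiary alcohol (3Z,5S,8S,9R,11R)
Conditions: PdCl2(dppf) (cat.), K3PO4, THF/H2O, 40 °C
Reagents that add atoms: none
Why: Suzuki–Miyaura coupling proceeds with retention at both partners and completes the E-diene, the gem-dimethyl terminus having no geometry to control.

Step 28
Reactants: 38 bicyclic diene
Product: 39 bicyclic diol: arm A primary alcohol, C5 tertiary alcohol, dienyl group on C11 (3Z,5S,8S,9R,11R)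
Conditions: Bu4NF, AcOH, THF, rt
Reagents that add atoms: none
Why: Fluoride-mediated desilylation buffered with acetic acid frees the arm A alcohol without harming the diene or the tertiary allylic alcohol.

Step 29
Reactants: 39 bicyclic diol; 40 hexadecanoyl chloride (palmitoyl chloride)
Product: 41 CNP0150666.1, the hexadecanoate of the arm A alcohol (3Z,5S,8S,9R,11R; dienyl 1E)
Conditions: pyridine, DMAP (cat.), CH2Cl2, 0 °C
Reagents that add atoms: none
Why: DMAP-catalysed acylation with the acid chloride esterifies the primary alcohol only, the tertiary allylic alcohol being too hindered to react at 0 °C.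

Compound list
1 | butane-1,4-diol | OCCCCO | starting material
2 | 2-(bromomethyl)naphthalene | BrCc1ccc2ccccc2c1 | starting material
3 | 4-(naphthalen-2-ylmethoxy)butan-1-ol | OCCCCOCc1ccc2ccccc2c1 | intermediate
4 | 4-(naphthalen-2-ylmethoxy)butanal | O=CCCCOCc1ccc2ccccc2c1 | intermediate
5 | methyl acrylate | C=CC(=O)OC | starting material
6 | methyl 3-hydroxy-2-methylidene-6-(naphthalen-2-ylmethoxy)hexanoate (racemic) | C=C(C(=O)OC)C(O)CCCOCc1ccc2ccccc2c1 | intermediate
7 | methyl (2Z)-2-(bromomethyl)-6-(naphthalen-2-ylmethoxy)hex-2-enoate | BrC/C(C(=O)OC)=C\CCCOCc1ccc2ccccc2c1 | intermediate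
8 | 4-methoxyphenol | Oc1ccc(OC)cc1 | starting material
9 | methyl (2E)-2-[(4-methoxyphenoxy)methyl]-6-(naphthalen-2-ylmethoxy)hex-2-enoate | COc1ccc(OC/C(C(=O)OC)=C\CCCOCc2ccc3ccccc3c2)cc1 | intermediate
10 | (2Z)-2-[(4-methoxyphenoxy)methyl]-6-(naphthalen-2-ylmethoxy)hex-2-en-1-ol | COc1ccc(OC/C(CO)=C\CCCOCc2ccc3ccccc3c2)cc1 | intermediate
11 | [(2R,3S)-2-[(4-methoxyphenoxy)methyl]-3-[3-(naphthalen-2-ylmethoxy)propyl]oxiran-2-yl]methanol | OC[C@]1(COc2ccc(OC)cc2)O[C@H]1CCCOCc1ccc2ccccc2c1 | intermediate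
12 | tert-butyldimethyl(prop-2-yn-1-yloxy)silane | C#CCO[Si](C)(C)C(C)(C)C | starting material
13 | lithium acetylide of 12 | [Li]C#CCO[Si](C)(C)C(C)(C)C | intermediate
14 | diethyl{3-[(tert-butyldimethylsilyl)oxy]prop-1-yn-1-yl}alane | CC[Al](CC)C#CCO[Si](C)(C)C(C)(C)C | intermediate
15 | (2R,3S)-6-[(tert-butyldimethylsilyl)oxy]-2-[(4-methoxyphenoxy)methyl]-3-[3-(naphthalen-2-ylmethoxy)propyl]hex-4-yne-1,2-diol | CC(C)(C)[Si](C)(C)OCC#C[C@H](CCCOCc1ccc2ccccc2c1)[C@](O)(COc1ccc(OC)cc1)CO | intermediate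
16 | (2S,3S)-6-[(tert-butyldimethylsilyl)oxy]-1-[(tert-butyldiphenylsilyl)oxy]-2-[(4-methoxyphenoxy)methyl]-3-[3-(naphthalen-2-ylmethoxy)propyl]hex-4-yn-2-ol | CC(C)(C)[Si](C)(C)OCC#C[C@H](CCCOCc1ccc2ccccc2c1)[C@](O)(COc1ccc(OC)cc1)CO[Si](c1ccccc1)(c1ccccc1)C(C)(C)C | intermediate
17 | (2S,3S)-6-[(tert-butyldimethylsilyl)oxy]-1-[(tert-butyldiphenylsilyl)oxy]-2-(methoxymethoxy)-2-[(4-methoxyphenoxy)methyl]-3-[3-(naphthalen-2-ylmethoxy)propyl]hex-4-yne | CC(C)(C)[Si](C)(C)OCC#C[C@H](CCCOCc1ccc2ccccc2c1)[C@](OCOC)(COc1ccc(OC)cc1)CO[Si](c1ccccc1)(c1ccccc1)C(C)(C)C | intermediate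
18 | (4S,5S)-6-[(tert-butyldiphenylsilyl)oxy]-5-(methoxymethoxy)-5-[(4-methoxyphenoxy)methyl]-4-[3-(naphthalen-2-ylmethoxy)propyl]hex-2-yn-1-ol | OCC#C[C@H](CCCOCc1ccc2ccccc2c1)[C@](OCOC)(COc1ccc(OC)cc1)CO[Si](c1ccccc1)(c1ccccc1)C(C)(C)C | intermediate
19 | (2E,4S,5S)-6-[(tert-butyldiphenylsilyl)oxy]-5-(methoxymethoxy)-5-[(4-methoxyphenoxy)methyl]-4-[3-(naphthalen-2-ylmethoxy)propyl]-2-(tributylstannyl)hex-2-en-1-ol | OC/C([Sn](CCCC)(CCCC)CCCC)=C\[C@H](CCCOCc1ccc2ccccc2c1)[C@](OCOC)(COc1ccc(OC)cc1)CO[Si](c1ccccc1)(c1ccccc1)C(C)(C)C | intermediate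
20 | (2E,4S,5S)-6-[(tert-butyldiphenylsilyl)oxy]-2-iodo-5-(methoxymethoxy)-5-[(4-methoxyphenoxy)methyl]-4-[3-(naphthalen-2-ylmethoxy)propyl]hex-2-en-1-ol | OC/C(I)=C\[C@H](CCCOCc1ccc2ccccc2c1)[C@](OCOC)(COc1ccc(OC)cc1)CO[Si](c1ccccc1)(c1ccccc1)C(C)(C)C | intermediate
21 | (2E,4S,5S)-1-bromo-6-[(tert-butyldiphenylsilyl)oxy]-2-iodo-5-(methoxymethoxy)-5-[(4-methoxyphenoxy)methyl]-4-[3-(naphthalen-2-ylmethoxy)propyl]hex-2-ene | BrC/C(I)=C\[C@H](CCCOCc1ccc2ccccc2c1)[C@](OCOC)(COc1ccc(OC)cc1)CO[Si](c1ccccc1)(c1ccccc1)C(C)(C)C | intermediate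
22 | ethynyltrimethylsilane | C#C[Si](C)(C)C | starting material
23 | (4E,6S,7S)-8-[(tert-butyldiphenylsilyl)oxy]-4-iodo-7-(methoxymethoxy)-7-[(4-methoxyphenoxy)methyl]-6-[3-(naphthalen-2-ylmethoxy)propyl]-1-(trimethylsilyl)oct-4-en-1-yne | C[Si](C)(C)C#CC/C(I)=C\[C@H](CCCOCc1ccc2ccccc2c1)[C@](OCOC)(COc1ccc(OC)cc1)CO[Si](c1ccccc1)(c1ccccc1)C(C)(C)C | intermediate
24 | (trimethylsilyl)methylmagnesium chloride | C[Si](C)(C)C[Mg]Cl | starting material
25 | (4E,6S,7S)-8-[(tert-butyldiphenylsilyl)oxy]-7-(methoxymethoxy)-7-[(4-methoxyphenoxy)methyl]-6-[3-(naphthalen-2-ylmethoxy)propyl]-1-(trimethylsilyl)-4-[(trimethylsilyl)methyl]oct-4-en-1-yne (key-step precursor; Me3SiCH2 trans to C8) | C[Si](C)(C)C#CCC(\C[Si](C)(C)C)=C/[C@H](CCCOCc1ccc2ccccc2c1)[C@](OCOC)(COc1ccc(OC)cc1)CO[Si](c1ccccc1)(c1ccccc1)C(C)(C)C | intermediate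
26 | tert-butyl{[(2S,3S,4R)-2-[(4-methoxyphenoxy)methyl]-3-[3-(naphthalen-2-ylmethoxy)propyl]-4-[5-(trimethylsilyl)pent-1-en-4-yn-2-yl]oxolan-2-yl]methoxy}diphenylsilane (key-step product) | O(Cc1ccc2ccccc2c1)CCC[C@H]1[C@H](C(=C)CC#C[Si](C)(C)C)CO[C@@]1(COc1ccc(OC)cc1)CO[Si](c1ccccc1)(c1ccccc1)C(C)(C)C | intermediate
27 | tert-butyl{[(2S,3S,4R)-4-(5-iodopent-1-en-4-yn-2-yl)-2-[(4-methoxyphenoxy)methyl]-3-[3-(naphthalen-2-ylmethoxy)propyl]oxolan-2-yl]methoxy}diphenylsilane | O(Cc1ccc2ccccc2c1)CCC[C@H]1[C@H](C(=C)CC#CI)CO[C@@]1(COc1ccc(OC)cc1)CO[Si](c1ccccc1)(c1ccccc1)C(C)(C)C | intermediate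
28 | tert-butyl{[(2S,3S,4R)-4-[(4Z)-5-iodopenta-1,4-dien-2-yl]-2-[(4-methoxyphenoxy)methyl]-3-[3-(naphthalen-2-ylmethoxy)propyl]oxolan-2-yl]methoxy}diphenylsilane | O(Cc1ccc2ccccc2c1)CCC[C@H]1[C@H](C(=C)C/C=C\I)CO[C@@]1(COc1ccc(OC)cc1)CO[Si](c1ccccc1)(c1ccccc1)C(C)(C)C | intermediate
29 | 3-[(2S,3S,4R)-2-{[(tert-butyldiphenylsilyl)oxy]methyl}-4-[(4Z)-5-iodopenta-1,4-dien-2-yl]-2-[(4-methoxyphenoxy)methyl]oxolan-3-yl]propan-1-ol | OCCC[C@H]1[C@H](C(=C)C/C=C\I)CO[C@@]1(COc1ccc(OC)cc1)CO[Si](c1ccccc1)(c1ccccc1)C(C)(C)C | intermediate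
30 | 3-[(2S,3S,4R)-2-{[(tert-butyldiphenylsilyl)oxy]methyl}-4-[(4Z)-5-iodopenta-1,4-dien-2-yl]-2-[(4-methoxyphenoxy)methyl]oxolan-3-yl]propanal | O=CCC[C@H]1[C@H](C(=C)C/C=C\I)CO[C@@]1(COc1ccc(OC)cc1)CO[Si](c1ccccc1)(c1ccccc1)C(C)(C)C | intermediate
31 | bicyclic allylic alcohol, (3Z)-cyclononene trans-fused to the tetrahydrofuran, C5 secondary carbinol (both epimers), arm B 4-methoxyphenyl ether, arm A TBDPS ether | C=C1C/C=C\C(O)CC[C@H]2[C@H]1CO[C@@]2(COc1ccc(OC)cc1)CO[Si](c1ccccc1)(c1ccccc1)C(C)(C)C | intermediate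
32 | bicyclic (3Z)-enone, C5 ketone, otherwise as 31 | C=C1C/C=C\C(=O)CC[C@H]2[C@H]1CO[C@@]2(COc1ccc(OC)cc1)CO[Si](c1ccccc1)(c1ccccc1)C(C)(C)C | intermediate
33 | bicyclic tertiary alcohol, (3Z,5S,8S,9R), arm B 4-methoxyphenyl ether, arm A TBDPS ether | C=C1C/C=C\[C@@](C)(O)CC[C@H]2[C@H]1CO[C@@]2(COc1ccc(OC)cc1)CO[Si](c1ccccc1)(c1ccccc1)C(C)(C)C | intermediate
34 | bicyclic diol, arm B primary alcohol, arm A TBDPS ether | C=C1C/C=C\[C@@](C)(O)CC[C@H]2[C@H]1CO[C@@]2(CO)CO[Si](c1ccccc1)(c1ccccc1)C(C)(C)C | intermediate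
35 | bicyclic aldehyde, arm B as CHO | C=C1C/C=C\[C@@](C)(O)CC[C@H]2[C@H]1CO[C@@]2(C=O)CO[Si](c1ccccc1)(c1ccccc1)C(C)(C)C | intermediate
36 | bicyclic (E)-iodoalkene, arm B as CH=CHI | C=C1C/C=C\[C@@](C)(O)CC[C@H]2[C@H]1CO[C@@]2(/C=C/I)CO[Si](c1ccccc1)(c1ccccc1)C(C)(C)C | intermediate
37 | 4,4,5,5-tetramethyl-2-(2-methylprop-1-en-1-yl)-1,3,2-dioxaborolane | CC(C)=CB1OC(C)(C)C(C)(C)O1 | starting material
38 | bicyclic diene, C11–(1E)-4-methylpenta-1,3-dienyl, arm A TBDPS ether | C=C1C/C=C\[C@@](C)(O)CC[C@H]2[C@H]1CO[C@@]2(/C=C/C=C(C)C)CO[Si](c1ccccc1)(c1ccccc1)C(C)(C)C | intermediate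
39 | bicyclic diol, arm A primary alcohol, C5 tertiary alcohol, dienyl group on C11 | C=C1C/C=C\[C@@](C)(O)CC[C@H]2[C@H]1CO[C@@]2(/C=C/C=C(C)C)CO | intermediate
40 | hexadecanoyl chloride | CCCCCCCCCCCCCCCC(=O)Cl | starting material
41 | CNP0150666.1, hexadecanoate of 39 at the arm A oxygen (3Z,5S,8S,9R,11R; dienyl 1E) | C=C1C/C=C\[C@@](C)(O)CC[C@H]2[C@H]1CO[C@@]2(/C=C/C=C(C)C)COC(=O)CCCCCCCCCCCCCCC | target

Total step count: 29. Longest linear sequence: 29 steps (from 1; the route is fully linear, 5, 8, 12, 22, 24, 37 and 40 being bought).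

Steps most likely to fail

Step 16. The acetal may ionise towards loss of the whole methoxymethyl group, or the allylsilane may be protodesilylated before the C9–C10 bond forms. The fallback changes how the cation is made. It sets out from 25: Me2BBr in CH2Cl2 at −78 °C should convert the methoxymethyl ether into the bromomethyl ether F1, which can ionise only to the C11–O=CH2 cation. AgOTf with 2,6-di-tert-butyl-4-methylpyridine at −78 °C then abstracts bromide, and the same ring closure comes back to the route at 26.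

Step 21. Intermolecular coupling or simple reduction of the alkenyl iodide may win over the entropically costly nine-membered closure. The fallback closes the ring by olefin metathesis at C3=C4 and sets out from 26. K2CO3 in MeOH should free the terminal alkyne F2, and semihydrogenation over Pd on CaCO3 poisoned with Pb(OAc)2 (quinoline) should give the allyl compound F3. DDQ then gives the alcohol F4 and Dess–Martin periodinane the aldehyde F5, to which CH2=CHMgBr adds to give the dienol F6. The second-generation Hoveyda–Grubbs catalyst in toluene at high dilution should then close the Z-cyclononene with loss of ethene (C4 now comes from the vinyl reagent), coming back to the route at 31.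

Step 23. Facial selectivity at the ring ketone may be poor, or the enone may enolise towards C2. The fallback forms the carbinol during ring closure instead of after it and sets out from 30. MeMgBr in THF at −78 °C gives the secondary carbinol F7 and Dess–Martin periodinane the methyl ketone F8. CrCl2 with catalytic NiCl2 in DMSO at high dilution then closes C4–C5 onto the ketone, so that C5 is set in a different transition state; this is expected to be slower than the aldehyde closure and comes back to the route at 33.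

Further compounds
F1 | step 16 | bromomethyl ether corresponding to 25 (OCH2Br in place of OCH2OCH3) | C[Si](C)(C)C#CCC(\C[Si](C)(C)C)=C/[C@H](CCCOCc1ccc2ccccc2c1)[C@](OCBr)(COc1ccc(OC)cc1)CO[Si](c1ccccc1)(c1ccccc1)C(C)(C)C
F2 | step 21 | terminal alkyne from 26 (pent-1-en-4-yn-2-yl on C9) | O(Cc1ccc2ccccc2c1)CCC[C@H]1[C@H](C(=C)CC#C)CO[C@@]1(COc1ccc(OC)cc1)CO[Si](c1ccccc1)(c1ccccc1)C(C)(C)C
F3 | step 21 | allyl compound (penta-1,4-dien-2-yl on C9) | O(Cc1ccc2ccccc2c1)CCC[C@H]1[C@H](C(=C)CC=C)CO[C@@]1(COc1ccc(OC)cc1)CO[Si](c1ccccc1)(c1ccccc1)C(C)(C)C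
F4 | step 21 | C5 alcohol of F3 | OCCC[C@H]1[C@H](C(=C)CC=C)CO[C@@]1(COc1ccc(OC)cc1)CO[Si](c1ccccc1)(c1ccccc1)C(C)(C)C
F5 | step 21 | C5 aldehyde of F3 | O=CCC[C@H]1[C@H](C(=C)CC=C)CO[C@@]1(COc1ccc(OC)cc1)CO[Si](c1ccccc1)(c1ccccc1)C(C)(C)C
F6 | step 21 | dienol, vinyl carbinol at C5 (both epimers) | C=CC(O)CC[C@H]1[C@H](C(=C)CC=C)CO[C@@]1(COc1ccc(OC)cc1)CO[Si](c1ccccc1)(c1ccccc1)C(C)(C)C
F7 | step 23 | secondary methyl carbinol from 30 (both epimers) | CC(O)CC[C@H]1[C@H](C(=C)C/C=C\I)CO[C@@]1(COc1ccc(OC)cc1)CO[Si](c1ccccc1)(c1ccccc1)C(C)(C)C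
F8 | step 23 | methyl ketone with the Z-alkenyl iodide | CC(=O)CC[C@H]1[C@H](C(=C)C/C=C\I)CO[C@@]1(COc1ccc(OC)cc1)CO[Si](c1ccccc1)(c1ccccc1)C(C)(C)C
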